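**Retrosynthetic overview**

- Ring numbering: C1 (ketone), C2 (bearing CH2CO2Me), C3 (=CH), C4 (carbinol), C5 (methine carrying the geranylgeranyl chain through C1'), C6 (CH2). The strategy rests on the unit C1(=O)–C6H2–C5H: it is what a formyl C1–H bond gives on adding across a 1,1-disubstituted C5=C6 alkene, while a (Z)-C2=C3 bond holds C1 and C4 on the same side.
- Disconnections, in retrosynthetic order: C4–O silyl ether; C1–C6 together with C5–H (rhodium alkene hydroacylation, which closes the only ring, the cyclohexenone, and sets C5); C1–C2 (formylation of a (Z)-vinyl iodide obtained by trans-hydroalumination–iodination of a propargylic alcohol); C3–C4 (asymmetric alkynylation, which sets C4).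
- Fragments: a C23 2-methylidene aldehyde from geranylgeraniol (bromide, cyanomethylation, nitrile reduction, α-methylenation) and 4,4,4-trimethoxybut-1-yne as a base-stable mask of methyl but-3-ynoate.

Key step: step 10

Remark (assumption): the (S,S) antipode of ProPhenol is taken to deliver the alkynyl group to the Si face of the 2-methylidene aldehyde; if the facial sense is the reverse, the (R,R) ligand is used.
Remark: DTBM-SEGPHOS is used as the antipode matched with the C4 centre of the (Z)-enal; a calibration run settles the choice.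

**Route**

Step 1
Reactants: 1 (2E,6E,10E)-geranylgeraniol
Product: 2 (2E,6E,10E)-geranylgeranyl bromide
Conditions: PBr3 (0.4 equiv), Et2O, −10 → 0 °C; used crude
Reagents that add atoms: phosphorus tribromide, BrP(Br)Br
Why: Bromination of a primary allylic alcohol with PBr3 through its phosphite ester should proceed by SN2 displacement at low temperature without allylic transposition or loss of the (E) geometry.

Step 2
Reactants: 2 (2E,6E,10E)-geranylgeranyl bromide; 3 acetonitrile
Product: 5 (4E,8E,12E)-5,9,13,17-tetramethyloctadeca-4,8,12,16-tetraenenitrile, via lithioacetonitrile 4 (not isolated)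
Conditions: CH3CN (3 equiv), n-BuLi (3 equiv), THF, −78 °C; then 2, −78 → −30 °C
Reagents that add atoms: none
Why: SN2 alkylation of cyanomethyllithium by the primary allylic bromide (α-alkylation of a nitrile anion) adds the two carbons that become C4 and C5, and the excess of anion should suppress dialkylation.

Step 3
Reactants: 5 (4E,8E,12E)-5,9,13,17-tetramethyloctadeca-4,8,12,16-tetraenenitrile
Product: 7 (4E,8E,12E)-5,9,13,17-tetramethyloctadeca-4,8,12,16-tetraenal, via N-aluminated aldimine 6 (not isolated)
Conditions: i-Bu2AlH (1.2 equiv), CH2Cl2, −78 °C; then 1 M aq. HCl, 0 °C, brief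
Reagents that add atoms: water, O
Why: Partial reduction of a nitrile with i-Bu2AlH stops at the N-aluminated aldimine, which hydrolysis converts into the aldehyde without over-reduction.

Step 4
Reactants: 7 (4E,8E,12E)-5,9,13,17-tetramethyloctadeca-4,8,12,16-tetraenal; 8 formaldehyde
Product: 9 (4E,8E,12E)-5,9,13,17-tetramethyl-2-methylideneoctadeca-4,8,12,16-tetraenal
Conditions: 37% aq. CH2O (1.2 equiv), pyrrolidine (10 mol%), propionic acid (10 mol%), i-PrOH, 45 °C; used promptly
Reagents that add atoms: none
Why: Amine-catalysed Mannich condensation with formaldehyde followed by elimination of the amine (organocatalytic α-methylenation of an aldehyde) installs the C5=C6 methylidene under conditions mild enough that the skipped C5=C6/C2'=C3' diene should not move into conjugation.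

Step 5
Reactants: 10 propargyl bromide; 11 tetramethyl orthocarbonate
Product: 13 4,4,4-trimethoxybut-1-yne, via propargylaluminium bromide 12 (not isolated)
Conditions: Al powder, HgCl2 (cat.), Et2O, 35 °C; then 11, −78 °C → rt; aq. NaOH work-up, distillation
Reagents that add atoms: none
Why: The propargyl/allenyl aluminium reagent should replace one methoxy group of the orthocarbonate by SE2' attack on the derived trialkoxycarbenium ion (orthoester synthesis from an organometallic and an orthocarbonate, the counterpart of the orthoformate route to but-3-ynal acetals), giving a homopropargylic orthoester that is inert to hydride and organolithium reagents.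

Step 6
Reactants: 9 (4E,8E,12E)-5,9,13,17-tetramethyl-2-methylideneoctadeca-4,8,12,16-tetraenal; 13 4,4,4-trimethoxybut-1-yne
Product: 15 (5R,8E,12E,16E)-1,1,1-trimethoxy-9,13,17,21-tetramethyl-6-methylidenedocosa-8,12,16,20-tetraen-3-yn-5-ol, via methylzinc alkynylide 14 (not isolated)
Conditions: 13 (3 equiv), Me2Zn (3 equiv), (S,S)-ProPhenol [2,6-bis{[(S)-2-(hydroxydiphenylmethyl)pyrrolidin-1-yl]methyl}-4-methylphenol] (20 mol%), Ph3P=O (40 mol%), toluene, 0 → 4 °C; aq. NaH2PO4/Na2HPO4 (pH 7) work-up; Et3N-deactivated silica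
Reagents that add atoms: none
Why: Dinuclear zinc–ProPhenol catalysed enantioselective alkynylation of an α,β-unsaturated aldehyde should add the zinc alkynylide 1,2 to the Si face of the formyl carbon (O > C5 > H), setting C4 as (R) in 15 (the centre that is (4R) in the target), while the orthoester avoids the alkyne-to-allene isomerisation of a free but-3-ynoate.

Step 7
Reactants: 15 (5R,8E,12E,16E)-1,1,1-trimethoxy-9,13,17,21-tetramethyl-6-methylidenedocosa-8,12,16,20-tetraen-3-yn-5-ol
Product: 17 (3Z,5S,8E,12E,16E)-3-iodo-1,1,1-trimethoxy-9,13,17,21-tetramethyl-6-methylidenedocosa-3,8,12,16,20-pentaen-5-ol, via cyclic alkenylaluminate 16 (not isolated)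
Conditions: NaAlH2(OCH2CH2OMe)2 (Red-Al, 2 equiv), Et2O, 0 °C → rt; EtOAc; then I2 (1.2 equiv), THF, −78 °C; cold aq. Na2S2O3/NaHCO3, then aq. KNaC4H4O6 (potassium sodium tartrate)
Reagents that add atoms: iodine, II
Why: Alkoxide-directed trans-hydroalumination of the propargylic alcohol delivers hydride to C3 and aluminium to C2 within a five-membered oxaluminate, and iodinolysis with retention (hydroalumination–iodination) gives the (Z)-vinyl iodide with iodine cis to C4, the C4 descriptor changing to (S) only because the CIP priorities switch.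

Step 8
Reactants: 17 (3Z,5S,8E,12E,16E)-3-iodo-1,1,1-trimethoxy-9,13,17,21-tetramethyl-6-methylidenedocosa-3,8,12,16,20-pentaen-5-ol
Product: 18 tert-butyl{[(3Z,5S,8E,12E,16E)-3-iodo-1,1,1-trimethoxy-9,13,17,21-tetramethyl-6-methylidenedocosa-3,8,12,16,20-pentaen-5-yl]oxy}dimethylsilane
Conditions: TBSCl (1.5 equiv), imidazole (3 equiv), 4-(dimethylamino)pyridine (cat.), DMF, rt; Et3N-deactivated silica
Reagents that add atoms: tert-butyldimethylsilyl chloride, CC(C)(C)[Si](C)(C)Cl
Why: Imidazole-mediated silylation of the secondary alcohol protects C4–OH under non-acidic conditions that leave the orthoester intact, and the silyl ether is needed so that the later (Z)-γ-oxygenated enal cannot close to a lactol and aromatise to a furan.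

Step 9
Reactants: 18 tert-butyl{[(3Z,5S,8E,12E,16E)-3-iodo-1,1,1-trimethoxy-9,13,17,21-tetramethyl-6-methylidenedocosa-3,8,12,16,20-pentaen-5-yl]oxy}dimethylsilane
Product: 22 methyl (3Z,5S,8E,12E,16E)-5-[tert-butyl(dimethyl)silyl]oxy-3-formyl-9,13,17,21-tetramethyl-6-methylidenedocosa-3,8,12,16,20-pentaenoate, via vinyllithium 19 (not isolated), via lithium hemiaminal alkoxide 20 (not isolated), via enal trimethyl orthoester 21 (not isolated)
Conditions: t-BuLi (2.1 equiv), Et2O, −78 °C, 20 min; DMF (5 equiv), −78 → −40 °C; then 0.2 M aq. HCl, THF, 0 °C, 15 min; product kept cold, neutral and dark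
Reagents that add atoms: N,N-dimethylformamide, CN(C)C=O; water, O
Why: Iodine–lithium exchange with retention of alkene geometry, formylation of the vinyllithium with DMF (Bouveault-type formylation) and a dilute acid work-up that also hydrolyses the acyclic orthoester to the methyl ester should give the (Z)-enal with C1 cis to C4, with no base ever touching the acidic CH2CO2Me group.

Step 10
Reactants: 22 methyl (3Z,5S,8E,12E,16E)-5-[tert-butyl(dimethyl)silyl]oxy-3-formyl-9,13,17,21-tetramethyl-6-methylidenedocosa-3,8,12,16,20-pentaenoate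
Product: 23 methyl 2-[(3R,4R)-3-[tert-butyl(dimethyl)silyl]oxy-6-oxo-4-[(2E,6E,10E)-3,7,11,15-tetramethylhexadeca-2,6,10,14-tetraen-1-yl]cyclohex-1-en-1-yl]acetate
Conditions: [Rh(cod)2]BF4 (10 mol%), DTBM-SEGPHOS [5,5'-bis{bis(3,5-di-tert-butyl-4-methoxyphenyl)phosphino}-4,4'-bi-1,3-benzodioxole] (11 mol%, the enantiomer that delivers 23), H2 (1 atm, 15 min) then Ar purge, 1,2-dichloroethane, 40 °C, dilute
Reagents that add atoms: none
Why: Proposed new method: a cationic monovalent rhodium bisphosphine complex should add oxidatively to the formyl C1–H bond of 22 to give a trivalent rhodium acyl hydride (which the side-chain ester carbonyl can chelate, slowing decarbonylation), the C5=C6 alkene then inserts with hydride going to C5 and rhodium to C6, and C1–C6 reductive elimination from the seven-membered acyl–alkyl rhodacycle releases 23. The closest known reaction types are the enantioselective rhodium hydroacylation of 4-substituted pent-4-enals to 3-substituted cyclopentanones and the six-ring hydroacylation of ortho-allylbenzaldehydes, in which an arene plays the part taken here by the (Z)-C2=C3 bond; closure of an acyclic (Z)-hexa-2,5-dienal is not established. The cyclohexenone ring closes in the 6-endo-trig mode with respect to C5=C6, the acyl carbon bonding to the terminal C6. The new C5 stereocentre is set by the face of hydride delivery (Re face of C5, taking C4 > C1' > C6, which leaves the chain cis to the C4 silyl ether), and the controlling element is the chiral bisphosphine in its pairing matched with the (S)-C4 centre. The step needs hydride at C5 and acyl at C6, which the 1,1-disubstitution of C5 secures because the opposite insertion would require a tertiary alkylrhodium and lead to a quaternary cyclopentenone. It also needs the skipped alkenes to stay in place, which a fast closure enforced by the cis C1/C4 arrangement of the (Z)-enal should favour over rhodium hydride chain-walking.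

Step 11
Reactants: 23 methyl 2-[(3R,4R)-3-[tert-butyl(dimethyl)silyl]oxy-6-oxo-4-[(2E,6E,10E)-3,7,11,15-tetramethylhexadeca-2,6,10,14-tetraen-1-yl]cyclohex-1-en-1-yl]acetate
Product: 24 methyl 2-[(3R,4R)-3-hydroxy-6-oxo-4-[(2E,6E,10E)-3,7,11,15-tetramethylhexadeca-2,6,10,14-tetraen-1-yl]cyclohex-1-en-1-yl]acetate
Conditions: HF·pyridine, pyridine, THF, 0 °C → rt
Reagents that add atoms: none
Why: Fluoride cleavage of the secondary silyl ether under buffered, non-basic conditions (desilylation) should free C4–OH without epimerisation, elimination or migration of the C2=C3 bond.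

**Compound list**

1 | (2E,6E,10E)-geranylgeraniol | OC/C=C(\C)CC/C=C(\C)CC/C=C(\C)CCC=C(C)C | starting material
2 | (2E,6E,10E)-geranylgeranyl bromide | BrC/C=C(\C)CC/C=C(\C)CC/C=C(\C)CCC=C(C)C | intermediate
3 | acetonitrile | CC#N | starting material
4 | lithioacetonitrile (cyanomethyllithium) | [Li]CC#N | intermediate (not isolated)
5 | (4E,8E,12E)-5,9,13,17-tetramethyloctadeca-4,8,12,16-tetraenenitrile | N#CCC/C=C(\C)CC/C=C(\C)CC/C=C(\C)CCC=C(C)C | intermediate
6 | N-(diisobutylalumanyl) aldimine of aldehyde 7 | CC(C)C[Al](CC(C)C)N=CCC/C=C(\C)CC/C=C(\C)CC/C=C(\C)CCC=C(C)C | intermediate (not isolated)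
7 | (4E,8E,12E)-5,9,13,17-tetramethyloctadeca-4,8,12,16-tetraenal | O=CCC/C=C(\C)CC/C=C(\C)CC/C=C(\C)CCC=C(C)C | intermediate
8 | formaldehyde | C=O | starting material
9 | (4E,8E,12E)-5,9,13,17-tetramethyl-2-methylideneoctadeca-4,8,12,16-tetraenal | O=CC(=C)C/C=C(\C)CC/C=C(\C)CC/C=C(\C)CCC=C(C)C | intermediate
10 | propargyl bromide (3-bromoprop-1-yne) | C#CCBr | starting material
11 | tetramethyl orthocarbonate (tetramethoxymethane) | COC(OC)(OC)OC | starting material
12 | prop-2-ynylaluminium dibromide (drawn for the propargyl/allenyl aluminium sesquibromide) | C#CC[Al](Br)Br | intermediate (not isolated)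
13 | 4,4,4-trimethoxybut-1-yne | C#CCC(OC)(OC)OC | intermediate
14 | methyl(4,4,4-trimethoxybut-1-yn-1-yl)zinc | C[Zn]C#CCC(OC)(OC)OC | intermediate (not isolated)
15 | (5R,8E,12E,16E)-1,1,1-trimethoxy-9,13,17,21-tetramethyl-6-methylidenedocosa-8,12,16,20-tetraen-3-yn-5-ol | COC(OC)(OC)CC#C[C@H](O)C(=C)C/C=C(\C)CC/C=C(\C)CC/C=C(\C)CCC=C(C)C | intermediate
16 | sodium bis(2-methoxyethoxy) alkenylaluminate chelate (five-membered C2–Al–O–C4 ring) | [Na+].COCCO[Al-]1(OCCOC)O[C@H](C(=C)C/C=C(\C)CC/C=C(\C)CC/C=C(\C)CCC=C(C)C)C=C1CC(OC)(OC)OC | intermediate (not isolated)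
17 | (3Z,5S,8E,12E,16E)-3-iodo-1,1,1-trimethoxy-9,13,17,21-tetramethyl-6-methylidenedocosa-3,8,12,16,20-pentaen-5-ol | COC(OC)(OC)C/C(I)=C/[C@H](O)C(=C)C/C=C(\C)CC/C=C(\C)CC/C=C(\C)CCC=C(C)C | intermediate
18 | tert-butyldimethylsilyl ether of 17 | COC(OC)(OC)C/C(I)=C/[C@H](O[Si](C)(C)C(C)(C)C)C(=C)C/C=C(\C)CC/C=C(\C)CC/C=C(\C)CCC=C(C)C | intermediate
19 | vinyllithium from 18 (lithium at C2, cis to C4) | COC(OC)(OC)C/C([Li])=C/[C@H](O[Si](C)(C)C(C)(C)C)C(=C)C/C=C(\C)CC/C=C(\C)CC/C=C(\C)CCC=C(C)C | intermediate (not isolated)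
20 | lithium α-(dimethylamino)alkoxide adduct of 19 with DMF | COC(OC)(OC)C/C(C(O[Li])N(C)C)=C/[C@H](O[Si](C)(C)C(C)(C)C)C(=C)C/C=C(\C)CC/C=C(\C)CC/C=C(\C)CCC=C(C)C | intermediate (not isolated)
21 | (2Z,4S,7E,11E,15E)-4-[tert-butyl(dimethyl)silyl]oxy-8,12,16,20-tetramethyl-5-methylidene-2-(2,2,2-trimethoxyethyl)henicosa-2,7,11,15,19-pentaenal | COC(OC)(OC)C/C(C=O)=C/[C@H](O[Si](C)(C)C(C)(C)C)C(=C)C/C=C(\C)CC/C=C(\C)CC/C=C(\C)CCC=C(C)C | intermediate (not isolated)
22 | methyl (3Z,5S,8E,12E,16E)-5-[tert-butyl(dimethyl)silyl]oxy-3-formyl-9,13,17,21-tetramethyl-6-methylidenedocosa-3,8,12,16,20-pentaenoate | COC(=O)C/C(C=O)=C/[C@H](O[Si](C)(C)C(C)(C)C)C(=C)C/C=C(\C)CC/C=C(\C)CC/C=C(\C)CCC=C(C)C | intermediate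
23 | methyl 2-[(3R,4R)-3-[tert-butyl(dimethyl)silyl]oxy-6-oxo-4-[(2E,6E,10E)-3,7,11,15-tetramethylhexadeca-2,6,10,14-tetraen-1-yl]cyclohex-1-en-1-yl]acetate | COC(=O)CC1=C[C@H](O[Si](C)(C)C(C)(C)C)[C@H](C/C=C(\C)CC/C=C(\C)CC/C=C(\C)CCC=C(C)C)CC1=O | intermediate
24 | methyl 2-[(3R,4R)-3-hydroxy-6-oxo-4-[(2E,6E,10E)-3,7,11,15-tetramethylhexadeca-2,6,10,14-tetraen-1-yl]cyclohex-1-en-1-yl]acetate (CNP0274044.1) | COC(=O)CC1=C[C@H](O)[C@H](C/C=C(\C)CC/C=C(\C)CC/C=C(\C)CCC=C(C)C)CC1=O | target

**Step count**

Total: 11 steps. Longest linear sequence: 10 steps (steps 1–4 and 6–11, from geranylgeraniol).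

**Steps most likely to fail**

Step 10. The acyl rhodium hydride may lose CO, the rhodium hydride may walk the C5=C6 bond into conjugation (towards C4 or C1'), the (Z)-enal may isomerise before closure, or hydride may reach the wrong face of C5. The fallback forms the same C1–C6 bond by an acyl radical. From 22, Pinnick oxidation (NaClO2, NaH2PO4, 2-methylbut-2-ene, t-BuOH/H2O) would give (2Z,4S,7E,11E,15E)-4-[tert-butyl(dimethyl)silyl]oxy-2-(2-methoxy-2-oxoethyl)-8,12,16,20-tetramethyl-5-methylidenehenicosa-2,7,11,15,19-pentaenoic acid F1. Treatment with PhSeSePh and PBu3 (CH2Cl2, rt) would convert it into the Se-phenyl selenoester F2. Slow addition of Bu3SnH with azobisisobutyronitrile in dilute benzene at 80 °C should generate the C1 acyl radical, which is expected to close 6-endo onto C6 because the substituent on C5 disfavours the 5-exo mode. The tertiary C5 ring radical should then take hydrogen from the stannane on the face away from the C4 silyl ether, leaving the chain cis to it, and the route is rejoined at 23.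

Step 9. The silyl group may migrate from oxygen to the lithiated carbon (retro-Brook shift), the vinyllithium may be protonated, or the (Z) geometry may erode during the acid work-up. The fallback replaces lithiation by cross-coupling and oxidation. From 18, Stille coupling with (tributylstannyl)methanol (Pd(PPh3)4, 1,4-dioxane, 80 °C) should give, with retention of geometry, (2Z,4S,7E,11E,15E)-4-[tert-butyl(dimethyl)silyl]oxy-8,12,16,20-tetramethyl-5-methylidene-2-(2,2,2-trimethoxyethyl)henicosa-2,7,11,15,19-pentaen-1-ol F3. Oxidation of this allylic alcohol with MnO2 (CH2Cl2, rt) would give the enal orthoester 21, which is hydrolysed with dilute aqueous acid as in step 9 to 22.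

Step 6. The hindered 2-substituted acrolein may add the zinc alkynylide slowly or with low enantioselectivity, and the enal may polymerise meanwhile. The fallback sets C4 by reduction instead of addition. The lithium acetylide of 13 (n-BuLi, THF, −78 °C) would be added to 9 to give racemic 1,1,1-trimethoxy-9,13,17,21-tetramethyl-6-methylidenedocosa-8,12,16,20-tetraen-3-yn-5-ol F4. MnO2 (CH2Cl2, rt) would oxidise it to (8E,12E,16E)-1,1,1-trimethoxy-9,13,17,21-tetramethyl-6-methylidenedocosa-8,12,16,20-tetraen-3-yn-5-one F5. CBS reduction with (R)-2-methyl-CBS-oxazaborolidine [(R)-1-methyl-3,3-diphenyltetrahydro-1H,3H-pyrrolo[1,2-c][1,3,2]oxazaborole] and catecholborane (toluene, −78 °C), the alkynyl arm acting as the small substituent, should then return (R)-alcohol 15.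

**Further compounds**

F1 | step 10 | (2Z,4S,7E,11E,15E)-4-[tert-butyl(dimethyl)silyl]oxy-2-(2-methoxy-2-oxoethyl)-8,12,16,20-tetramethyl-5-methylidenehenicosa-2,7,11,15,19-pentaenoic acid | COC(=O)C/C(C(=O)O)=C/[C@H](O[Si](C)(C)C(C)(C)C)C(=C)C/C=C(\C)CC/C=C(\C)CC/C=C(\C)CCC=C(C)C
F2 | step 10 | Se-phenyl selenoester of F1 | COC(=O)C/C(C(=O)[Se]c1ccccc1)=C/[C@H](O[Si](C)(C)C(C)(C)C)C(=C)C/C=C(\C)CC/C=C(\C)CC/C=C(\C)CCC=C(C)C
F3 | step 9 | (2Z,4S,7E,11E,15E)-4-[tert-butyl(dimethyl)silyl]oxy-8,12,16,20-tetramethyl-5-methylidene-2-(2,2,2-trimethoxyethyl)henicosa-2,7,11,15,19-pentaen-1-ol | COC(OC)(OC)C/C(CO)=C/[C@H](O[Si](C)(C)C(C)(C)C)C(=C)C/C=C(\C)CC/C=C(\C)CC/C=C(\C)CCC=C(C)C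
F4 | step 6 | racemic (8E,12E,16E)-1,1,1-trimethoxy-9,13,17,21-tetramethyl-6-methylidenedocosa-8,12,16,20-tetraen-3-yn-5-ol | COC(OC)(OC)CC#CC(O)C(=C)C/C=C(\C)CC/C=C(\C)CC/C=C(\C)CCC=C(C)C
F5 | step 6 | (8E,12E,16E)-1,1,1-trimethoxy-9,13,17,21-tetramethyl-6-methylidenedocosa-8,12,16,20-tetraen-3-yn-5-one | COC(OC)(OC)CC#CC(=O)C(=C)C/C=C(\C)CC/C=C(\C)CC/C=C(\C)CCC=C(C)C
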